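**Plan**
- Retrosynth­esis: the nine O-benzyl groups come off first and the C3–O bond is traced back to C3–B. The upper pyran ring is then cut at O1–C2 and C3–C4, and last the C4–C8″ link is cut between the carbinol carbon and C8 of the catechin unit.
- The cut is possible because C4 of the upper pyran ring is benzylic both to the 7,8-dioxygenated A ring and to C8″ of the catechin unit. O1, C8a, C4a and C4 are therefore a masked o-quinone methide, and the three contiguous trans substituents on C2, C3 and C4 map onto an E-alkene.
- Forward: (+)-catechin is benzylated, brominated at C8 and lithiated, then added to a 2-O-allyl pyrogallol aldehyde (C4–C8″ bond). Deallylation gives the 2-hydroxybenzhydrol.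
- The upper pyran ring, the only ring made, closes in an acid-catalysed [4+2] reaction of the derived quinone methide with an (E)-styrylboronate. C–B oxidation and hydrogenolysis finish the synthesis.
- Stereochemistry: C2″ and C3″ come from (+)-catechin. C2/C3 trans comes from the E-alkene, C2/C4 cis from endo approach, the absolute face from the chiral phosphoric acid, and C3–OH from stereoretentive oxidation.

Key step: step 10

Assumption: the sense of facial induction by TRIP in step 10 is not assigned in advance, and the route is written for the enantiomer that delivers 15; carbinols 10 and 11 are handled as mixtures of epimers because that centre becomes planar in step 10.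

**Step 1**
Reactants: 1 (+)-catechin
Product: 2 5,7,3′,4′-tetra-O-benzyl-(+)-catechin
Conditions: BnBr (4.4 equiv), K2CO3, DMF, 0 °C → rt
Reagents that add atoms: benzyl bromide, BrCc1ccccc1
Why: Williamson etherification in which carbonate ionises only the four phenols, so the secondary 3-OH stays free and no stereocentre is touched.

**Step 2**
Reactants: 2 5,7,3′,4′-tetra-O-benzyl-(+)-catechin
Product: 3 3,5,7,3′,4′-penta-O-benzyl-(+)-catechin
Conditions: NaH, BnBr, cat. Bu4NI, DMF, 0 °C → rt
Reagents that add atoms: benzyl bromide, BrCc1ccccc1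
Why: Williamson etherification of the secondary alkoxide; with every phenol already capped the base cannot open the pyran ring through a quinone methide, so C2 and C3 keep their configuration.

**Step 3**
Reactants: 3 3,5,7,3′,4′-penta-O-benzyl-(+)-catechin
Product: 4 8-bromo-3,5,7,3′,4′-penta-O-benzyl-(+)-catechin
Conditions: NBS (1.0 equiv), CH2Cl2, −78 °C → 0 °C
Reagents that add atoms: N-bromosuccinimide, O=C1CCC(=O)N1Br
Why: Electrophilic aromatic bromination; in 5,7-di-O-benzylflavans C8 is the most nucleophilic ring position and NBS at low temperature is known to brominate it in preference to C6 and ring B.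

**Step 4**
Reactants: 5 2,3,4-trihydroxybenzaldehyde
Product: 6 2,3,4-tris(benzyloxy)benzaldehyde
Conditions: BnBr (3.5 equiv), K2CO3, DMF, 60 °C
Reagents that add atoms: benzyl bromide, BrCc1ccccc1
Why: Williamson etherification of all three phenols, warmed so that the hydrogen-bonded 2-OH also reacts.

**Step 5**
Reactants: 6 2,3,4-tris(benzyloxy)benzaldehyde
Product: 7 3,4-bis(benzyloxy)-2-hydroxybenzaldehyde
Conditions: MgBr2·OEt2 (1.5 equiv), toluene/Et2O, reflux; then 1 M HCl
Reagents that add atoms: none
Why: Chelation-controlled ether cleavage; magnesium binds the aldehyde oxygen and the ortho ether oxygen, so bromide removes only the 2-O-benzyl group, a known selective ortho-debenzylation of aryl carbonyl compounds.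

**Step 6**
Reactants: 7 3,4-bis(benzyloxy)-2-hydroxybenzaldehyde
Product: 8 2-(allyloxy)-3,4-bis(benzyloxy)benzaldehyde
Conditions: allyl bromide, K2CO3, DMF, 50 °C
Reagents that add atoms: allyl bromide, C=CCBr
Why: Williamson etherification; allyl is preferred to a silyl group because an ortho silyl ether could migrate to the alkoxide formed in step 7 and release the quinone methide too early, whereas allyl is inert to aryllithiums and leaves under neutral Pd(0) conditions.

**Step 7**
Reactants: 4 8-bromo-3,5,7,3′,4′-penta-O-benzyl-(+)-catechin; 8 2-(allyloxy)-3,4-bis(benzyloxy)benzaldehyde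
Product: 10 [2-(allyloxy)-3,4-bis(benzyloxy)phenyl](penta-O-benzylcatechin-8-yl)methanol as a mixture of carbinol epimers, via 8-lithio-penta-O-benzylcatechin 9 (not isolated)
Conditions: t-BuLi (2.0 equiv), THF, −78 °C; then 8, −78 → −40 °C; then H2O
Reagents that add atoms: none
Why: Bromine–lithium exchange followed by 1,2-addition of the aryllithium to the aldehyde, as known for 8-lithiated benzylated flavan-3-ols and carbonyl compounds; the new carbinol centre forms without control and both epimers are carried on because it becomes sp2 in step 10.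

**Step 8**
Reactants: 10 [2-(allyloxy)-3,4-bis(benzyloxy)phenyl](penta-O-benzylcatechin-8-yl)methanol
Product: 11 [3,4-bis(benzyloxy)-2-hydroxyphenyl](penta-O-benzylcatechin-8-yl)methanol as a mixture of carbinol epimers
Conditions: Pd(PPh3)4 (5 mol%), morpholine (5 equiv), THF, rt; chromatography on Et3N-deactivated silica
Reagents that add atoms: none
Why: Tsuji–Trost-type deallylation in which Pd(0) ionises the aryl allyl ether and morpholine traps the π-allyl complex, under neutral to basic conditions that leave the acid-labile diarylcarbinol and all benzyl ethers intact.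

**Step 9**
Reactants: 12 3,4-bis(benzyloxy)benzaldehyde
Product: 13 (E)-2-[3,4-bis(benzyloxy)phenyl]vinylboronic acid pinacol ester
Conditions: TMP, n-BuLi, THF, 0 °C (LiTMP); CH2(Bpin)2, 0 °C; then 12, −78 °C → rt
Reagents that add atoms: bis[(pinacolato)boryl]methane, CC1(C)OB(CB2OC(C)(C)C(C)(C)O2)OC1(C)C
Why: Boron–Wittig olefination; the α-lithiated geminal bis(boronate) adds to the aldehyde and syn-eliminates a B–O unit, which for aldehydes is known to give the (E)-alkenylboronate.

**Step 10**
Reactants: 11 [3,4-bis(benzyloxy)-2-hydroxyphenyl](penta-O-benzylcatechin-8-yl)methanol; 13 (E)-2-[3,4-bis(benzyloxy)phenyl]vinylboronic acid pinacol ester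
Product: 15 nona-O-benzyl 2,3-trans-3,4-trans-3-(pinacolatoboryl)-4-(catechin-8-yl)flavan, via o-quinone methide 14 (not isolated)
Conditions: TRIP (10 mol%, enantiomer that gives 15), 13 (2 equiv), 5 Å MS, toluene, −20 °C → rt
Reagents that add atoms: none
Why: Proposed new method: the phosphoric acid dehydrates either epimer of 11 to the E-configured o-quinone methide 14, whose O1=C8a–C4a=C4 unit takes up the electron-rich alkene of 13 in an inverse-electron-demand hetero-Diels–Alder reaction that is concerted but asynchronous, the boron-bearing carbon bonding to C4 first while the charge building at the other alkene carbon is stabilised by its 3,4-bis(benzyloxy)phenyl group and by hyperconjugation from the C–B bond before O1 closes onto it. The closest known reaction type is the chiral phosphoric acid-catalysed [4+2] cycloaddition of in situ generated o-quinone methides with styrenes; an alkenylboronate has not served as the 2π partner, and the pinacol ester is chosen because it does not exchange onto the phenolic oxygen, which the known boron-to-carbon alkenyl transfer to quinone methides requires. The upper pyran ring closes by an intermolecular [4+2] cycloaddition that forms O1–C2 and C3–C4 in one six-membered transition state and restores the aromatic A ring. C2 and C3 come out trans because addition across the E-alkene is suprafacial, C4 comes out cis to the C2 aryl group and trans to boron because that aryl group lies endo to the E-quinone methide, and the absolute configuration of all three centres follows from the face of 14 left open by the phosphate hydrogen-bonded to its oxygen. The step needs regioselectivity (aryl-bearing carbon to O1), which the polarisation of the styrene secures; retention of boron, which low temperature, a non-polar solvent and the non-exchanging pinacol ester favour; and facial control independent of the remote catechin centres, which rests on the catalyst and is backed by the all-equatorial product also being the thermodynamic one should C2–O1 ionise reversibly.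

**Step 11**
Reactants: 15 nona-O-benzyl 2,3-trans-3,4-trans-3-(pinacolatoboryl)-4-(catechin-8-yl)flavan
Product: 16 nona-O-benzyl ether of the target with free 3-OH
Conditions: NaBO3·4H2O, THF/H2O (1:1), rt
Reagents that add atoms: sodium perborate (used as the tetrahydrate), [Na+].[O-]OB=O
Why: Peroxoborate oxidation of the C–B bond by 1,2-shift of carbon from boron to oxygen proceeds with retention, so C3 keeps the configuration set in step 10; the same C3–B to C3–OH change is known for 3-borylated flavans and chromans obtained by hydroboration of flav-3-enes.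

**Step 12**
Reactants: 16 nona-O-benzyl ether of the target with free 3-OH
Product: 17 target nonaphenol CNP0231186.1
Conditions: H2 (1 atm), 20% Pd(OH)2/C, THF/MeOH/H2O, rt; filtration and lyophilisation under argon
Reagents that add atoms: none
Why: Heterogeneous hydrogenolysis of the nine O-benzyl ethers over Pearlman's catalyst is the standard end-game for benzylated proanthocyanidins; the cyclic C2–O1 ether and the C4–C8″ bond are known to survive and no stereocentre is touched.

**Compound list**
1 | (+)-catechin, (2R,3S)-2-(3,4-dihydroxyphenyl)chromane-3,5,7-triol | Oc1cc(O)c2c(c1)O[C@H](c1ccc(O)c(O)c1)[C@@H](O)C2 | starting material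
2 | 5,7,3′,4′-tetra-O-benzyl-(+)-catechin (2R,3S) | C(c1ccccc1)Oc1cc(OCc2ccccc2)c2c(c1)O[C@H](c1ccc(OCc3ccccc3)c(OCc3ccccc3)c1)[C@@H](O)C2 | intermediate
3 | 3,5,7,3′,4′-penta-O-benzyl-(+)-catechin (2R,3S) | C(c1ccccc1)Oc1cc(OCc2ccccc2)c2c(c1)O[C@H](c1ccc(OCc3ccccc3)c(OCc3ccccc3)c1)[C@@H](OCc1ccccc1)C2 | intermediate
4 | 8-bromo-3,5,7,3′,4′-penta-O-benzyl-(+)-catechin (2R,3S) | C(c1ccccc1)Oc1cc(OCc2ccccc2)c2c(c1Br)O[C@H](c1ccc(OCc3ccccc3)c(OCc3ccccc3)c1)[C@@H](OCc1ccccc1)C2 | intermediate
5 | 2,3,4-trihydroxybenzaldehyde | O=Cc1ccc(O)c(O)c1O | starting material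
6 | 2,3,4-tris(benzyloxy)benzaldehyde | O=Cc1ccc(OCc2ccccc2)c(OCc2ccccc2)c1OCc1ccccc1 | intermediate
7 | 3,4-bis(benzyloxy)-2-hydroxybenzaldehyde | O=Cc1ccc(OCc2ccccc2)c(OCc2ccccc2)c1O | intermediate
8 | 2-(allyloxy)-3,4-bis(benzyloxy)benzaldehyde | O=Cc1ccc(OCc2ccccc2)c(OCc2ccccc2)c1OCC=C | intermediate
9 | 8-lithio-3,5,7,3′,4′-penta-O-benzyl-(+)-catechin | C(c1ccccc1)Oc1cc(OCc2ccccc2)c2c(c1[Li])O[C@H](c1ccc(OCc3ccccc3)c(OCc3ccccc3)c1)[C@@H](OCc1ccccc1)C2 | intermediate (not isolated)
10 | [2-(allyloxy)-3,4-bis(benzyloxy)phenyl][(2R,3S)-penta-O-benzylcatechin-8-yl]methanol, both carbinol epimers (carbinol centre left undefined) | C(c1ccccc1)Oc1cc(OCc2ccccc2)c2c(c1C(O)c1ccc(OCc3ccccc3)c(OCc3ccccc3)c1OCC=C)O[C@H](c1ccc(OCc3ccccc3)c(OCc3ccccc3)c1)[C@@H](OCc1ccccc1)C2 | intermediate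
11 | [3,4-bis(benzyloxy)-2-hydroxyphenyl][(2R,3S)-penta-O-benzylcatechin-8-yl]methanol, both carbinol epimers (carbinol centre left undefined) | C(c1ccccc1)Oc1cc(OCc2ccccc2)c2c(c1C(O)c1ccc(OCc3ccccc3)c(OCc3ccccc3)c1O)O[C@H](c1ccc(OCc3ccccc3)c(OCc3ccccc3)c1)[C@@H](OCc1ccccc1)C2 | intermediate
12 | 3,4-bis(benzyloxy)benzaldehyde | O=Cc1ccc(OCc2ccccc2)c(OCc2ccccc2)c1 | starting material
13 | (E)-2-[3,4-bis(benzyloxy)phenyl]vinylboronic acid pinacol ester | CC1(C)OB(/C=C/c2ccc(OCc3ccccc3)c(OCc3ccccc3)c2)OC1(C)C | intermediate
14 | (6E)-2,3-bis(benzyloxy)-6-[(penta-O-benzylcatechin-8-yl)methylidene]cyclohexa-2,4-dien-1-one (o-quinone methide) | O=C1C(OCc2ccccc2)=C(OCc2ccccc2)C=C/C1=C\c1c(OCc2ccccc2)cc(OCc2ccccc2)c2c1O[C@H](c1ccc(OCc3ccccc3)c(OCc3ccccc3)c1)[C@@H](OCc1ccccc1)C2 | intermediate (not isolated)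
15 | 7,8-bis(benzyloxy)-2-[3,4-bis(benzyloxy)phenyl]-3-(pinacolatoboryl)-4-[(2R,3S)-penta-O-benzylcatechin-8-yl]chromane, 2,3-trans-3,4-trans, same spatial arrangement as 16 | C(c1ccccc1)Oc1ccc([C@H]2Oc3c(ccc(OCc4ccccc4)c3OCc3ccccc3)[C@@H](c3c(OCc4ccccc4)cc(OCc4ccccc4)c4c3O[C@H](c3ccc(OCc5ccccc5)c(OCc5ccccc5)c3)[C@@H](OCc3ccccc3)C4)[C@@H]2B6OC(C)(C)C(C)(C)O6)cc1OCc1ccccc1 | intermediate
16 | (2R,3S,4S)-7,8-bis(benzyloxy)-2-[3,4-bis(benzyloxy)phenyl]-4-[(2R,3S)-penta-O-benzylcatechin-8-yl]chroman-3-ol | C(c1ccccc1)Oc1ccc([C@H]2Oc3c(ccc(OCc4ccccc4)c3OCc3ccccc3)[C@@H](c3c(OCc4ccccc4)cc(OCc4ccccc4)c4c3O[C@H](c3ccc(OCc5ccccc5)c(OCc5ccccc5)c3)[C@@H](OCc3ccccc3)C4)[C@@H]2O)cc1OCc1ccccc1 | intermediate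
17 | CNP0231186.1, (2R,3S,4S)-2-(3,4-dihydroxyphenyl)-4-[(2R,3S)-2-(3,4-dihydroxyphenyl)-3,5,7-trihydroxychroman-8-yl]chromane-3,7,8-triol | Oc1ccc([C@H]2Oc3c(ccc(O)c3O)[C@@H](c3c(O)cc(O)c4c3O[C@H](c3ccc(O)c(O)c3)[C@@H](O)C4)[C@@H]2O)cc1O | target

**Step count**
Total steps: 12. Longest linear sequence: 8 steps (1 → 2 → 3 → 4 → 10 → 11 → 15 → 16 → 17; the aldehyde branch from 5 is equally long).

**Steps most likely to fail**

Step 10. Three processes may defeat it. After the first C–C bond forms, the β-boryl benzylic cation may lose boron instead of closing the ring (deborylative alkenyl transfer). The stabilised quinone methide may alkylate C6 of a second catechin nucleus. The catalyst may fail to control the face against the resident catechin centres. The fallback uses known chemistry and turns the alkenyl transfer into the intended reaction; it sets out from 13 and 11.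
- 13 is cleaved with NaIO4/NH4OAc in aqueous acetone to (E)-2-[3,4-bis(benzyloxy)phenyl]vinylboronic acid F1.
- F1 is esterified with ethanol over molecular sieves to diethyl (E)-2-[3,4-bis(benzyloxy)phenyl]vinylboronate F2.
- F2 is added to the quinone methide released from 11 under 3,3′-dibromo-BINOL catalysis (chiral-biphenol-catalysed conjugate alkenylation of o-quinone methides). This should give 2,3-bis(benzyloxy)-6-[(E)-3-(3,4-bis(benzyloxy)phenyl)-1-(penta-O-benzylcatechin-8-yl)allyl]phenol F3, with the C4 configuration set by the diol.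
- The alkene of F3 is epoxidised with buffered m-CPBA at low temperature; the face is selected by the adjacent stereocentre, with the Shi ketone as the catalyst-controlled variant. This gives the trans-epoxide F4.
- A trace of CSA then induces 6-endo opening of F4 at the benzylic carbon by the phenol. Net anti addition across the E-alkene gives the 2,3-trans ring.
- The sequence returns to the route at 16 and bypasses 15 and step 11.

Step 7. Benzylic deprotonation of the benzyl ethers may compete with the halogen–lithium exchange. The di-ortho-substituted aryllithium may also be protonated, or may add too slowly to the hindered aldehyde. The fallback replaces the organometallic union by acylation and sets out from 8 and 3.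
- Pinnick oxidation of 8 (NaClO2, NaH2PO4, 2-methyl-2-butene) gives 2-(allyloxy)-3,4-bis(benzyloxy)benzoic acid F5.
- Its mixed anhydride with TFAA acylates 3 at C8, the position that also brominates, in a Friedel–Crafts reaction. This gives [2-(allyloxy)-3,4-bis(benzyloxy)phenyl](penta-O-benzylcatechin-8-yl)methanone F6; any C6 isomer is removed by chromatography.
- LiAlH4 in THF reduces the ketone, and the sequence returns to the route at 10.

Step 11. The hydroxy- or peroxy-boronate complex sits anti-periplanar to the C2–O1 bond and may undergo β-elimination with opening of the pyran ring. The hindered secondary boronate may also oxidise too slowly. The fallback sets out from 15.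
- KHF2 in MeOH/H2O converts 15 into the potassium trifluoroborate F7.
- Oxone in acetone/water oxidises F7 within minutes with retention (oxidation of organotrifluoroborates), and the sequence returns to the route at 16.

**Further compounds**
F1 | step 10 | (E)-2-[3,4-bis(benzyloxy)phenyl]vinylboronic acid | OB(O)/C=C/c1ccc(OCc2ccccc2)c(OCc2ccccc2)c1
F2 | step 10 | diethyl (E)-2-[3,4-bis(benzyloxy)phenyl]vinylboronate | CCOB(OCC)/C=C/c1ccc(OCc2ccccc2)c(OCc2ccccc2)c1
F3 | step 10 | 2,3-bis(benzyloxy)-6-[(E)-3-(3,4-bis(benzyloxy)phenyl)-1-(penta-O-benzylcatechin-8-yl)allyl]phenol, allylic centre configured as C4 of 16 | Oc1c(ccc(OCc2ccccc2)c1OCc1ccccc1)[C@@H](c1c(OCc2ccccc2)cc(OCc2ccccc2)c2c1O[C@H](c1ccc(OCc3ccccc3)c(OCc3ccccc3)c1)[C@@H](OCc1ccccc1)C2)/C=C/c1ccc(OCc2ccccc2)c(OCc2ccccc2)c1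
F4 | step 10 | 2,3-bis(benzyloxy)-6-{(penta-O-benzylcatechin-8-yl)[trans-3-(3,4-bis(benzyloxy)phenyl)oxiran-2-yl]methyl}phenol | Oc1c(ccc(OCc2ccccc2)c1OCc1ccccc1)[C@@H](c1c(OCc2ccccc2)cc(OCc2ccccc2)c2c1O[C@H](c1ccc(OCc3ccccc3)c(OCc3ccccc3)c1)[C@@H](OCc1ccccc1)C2)[C@@H]1O[C@H]1c1ccc(OCc2ccccc2)c(OCc2ccccc2)c1
F5 | step 7 | 2-(allyloxy)-3,4-bis(benzyloxy)benzoic acid | OC(=O)c1ccc(OCc2ccccc2)c(OCc2ccccc2)c1OCC=C
F6 | step 7 | [2-(allyloxy)-3,4-bis(benzyloxy)phenyl][(2R,3S)-penta-O-benzylcatechin-8-yl]methanone | C(c1ccccc1)Oc1cc(OCc2ccccc2)c2c(c1C(=O)c1ccc(OCc3ccccc3)c(OCc3ccccc3)c1OCC=C)O[C@H](c1ccc(OCc3ccccc3)c(OCc3ccccc3)c1)[C@@H](OCc1ccccc1)C2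
F7 | step 11 | potassium trifluoroborate corresponding to 15 (BF3K in place of Bpin at C3, same configuration) | C(c1ccccc1)Oc1ccc([C@H]2Oc3c(ccc(OCc4ccccc4)c3OCc3ccccc3)[C@@H](c3c(OCc4ccccc4)cc(OCc4ccccc4)c4c3O[C@H](c3ccc(OCc5ccccc5)c(OCc5ccccc5)c3)[C@@H](OCc3ccccc3)C4)[C@@H]2[B-](F)(F)F)cc1OCc1ccccc1.[K+]
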